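## The problem

Lehualide K 13 is a symmetrical disulfide. Two identical 3,4-dimethoxy-5-methyl-2H-pyran-2-ones, each with an unbranched ten-carbon chain at C6, are joined only through the S–S bond at the chain ends. No ring is fused to another and there is no stereogenic centre, so the task reduces to one pyranone monomer with a terminal sulfur and a late oxidative dimerisation. The difficulty lies in the heterocycle: C3, C4, C5 and C6 are all substituted and both C3 and C4 carry oxygen. Enolate-based pyranone syntheses need either an extra oxidation at C3 or a pre-oxygenated acyl unit, and in either case a methylation that must distinguish the 4-hydroxyl from the lactone carbonyl oxygen. The groups that will not survive rough treatment are the disulfide and the thiol before it (cleaved by phosphines, low-valent metals and strong nucleophiles, and a poison for palladium) and the pyranone itself, a vinylogous carbonate that alkoxides can open at C2. Sulfur therefore has to arrive after all metal chemistry and under mild conditions. The enabling feature is that the lactone carbonyl C2, the methoxy-bearing C3 and C4 and the methyl-bearing C5 form a contiguous four-carbon unit with the oxidation pattern of dimethyl squarate 1, while O1 and C6 are the oxygen and carbon of a ketone attached to C5; the pyranone is thus a valence isomer of a 4-acyl-4-methyl-2,3-dimethoxycyclobutenone. The only stereocentre on the way is the quaternary C4 of that cyclobutenone, which is formed as a racemate and disappears when it becomes the sp2 carbon C5.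

## Retrosynthesis

**S–S and C–S bonds.** The S–S bond of 13 is cut first, to two molecules of thiol 12. It is the only bond joining the halves, and symmetrical oxidation of a thiol needs no differentiation of ends. The thiol is traced through thioacetate 11 to the primary chloride 10 (C–S cut). Cutting a chain C–C bond instead, or carrying the disulfide from the start, would expose sulfur to the palladium and organozinc chemistry that builds the ring. Chloride 10 has about half the mass of 13 and no sulfur. The forward steps ask only for an SN2 displacement at a primary carbon, a thioester methanolysis and a mild oxidation, all of which the pyranone must outlast.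

**O1–C2 bond of the pyranone (key cut).** In 10 the lactone bond O1–C2 is cut to give acylvinylketene 9, and a bond between the former C2 and C5 then closes the four-membered ring of cyclobutenone 8. The neighbouring ring cuts (C3–C4 by ester condensation, C4–C5 by cross-coupling, C5–C6 by acylation) all lead to open-chain precursors in which the 3,4-dioxygenation must be assembled and then methylated selectively. This cut instead moves the whole oxygen pattern into a four-membered ring where it already exists. Compound 8 is an isomer of 10, so nothing is gained in atom count, but its quaternary carbon is a natural point of union for three small pieces. The forward reaction needs only heat, and it needs the acyl group to turn inward as the ring opens.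

**C4–C(acyl) and C(acyl)–CH2 bonds.** Cyclobutenone 8 is cut at both bonds of the ketone carbonyl into the tertiary allylic benzoate 4, carbon monoxide 7 and alkylzinc bromide 6.
- C4 cannot be acylated as a nucleophile, because the enolate of a cyclobut-2-enone is a cyclic four-electron system. It must be the electrophile, and a leaving group on C4 that zerovalent palladium ionises makes it one.
- A benzoate is preferred to a halide. It is made without acid from alkoxide 3, whereas halogenating reagents would ionise the C4–O bond with help from the C2 methoxy group, and the cation so formed sheds that O-methyl group.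
- An alkylzinc halide is preferred to the alkenyl- and aryltin reagents known in carbonylative couplings of 4-halocyclobutenones. It delivers the saturated chain directly, transmetalates at 20 °C, and leaves the ring ketone and the chain chloride alone. Allylic benzoates are the established electrophiles for its three-component ketone synthesis with carbon monoxide.
- The forward reaction must take up carbon monoxide before the C–C bond forms and must deliver the acyl group to C4 and not to C2, the other terminus of the oxocyclobutenyl unit.

The precursors are a seven-carbon ring piece, a one-carbon unit and a ten-carbon chain.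

**C4–CH3 and C–Zn bonds.** Benzoate 4 is cut at the C4–methyl bond and the ester O–C bond to dimethyl squarate 1 and methyllithium 2, by way of alkoxide 3. Zinc reagent 6 comes from 1-bromo-10-chlorodecane 5 by zinc insertion into the C–Br bond. Both are single operations on commercial materials. The forward reactions must stop at mono-addition to 1, which the alkoxide of 3 secures by deactivating the remaining carbonyl, and must distinguish bromide from chloride in 5.

## Roads not taken

Alternative 1: The cut is at the two C5–C6 bonds of an open-chain form of both rings, made in two directions from a core that already holds the S–S bond. The core is the diacid dichloride 11,11'-disulfanediyldi(undecanoyl chloride) A1. The nucleophile is the bis(silyl enol ether) 1,2-dimethoxy-1,3-bis(trimethylsilyloxy)penta-1,3-diene A2. Under Me3SiOTf catalysis two equivalents of diene A2 would attack the two acid chloride ends of A1 through their terminal carbon and give the bis(3,5-dioxo ester) A3. No ring closes in this step; two lactonisations and two O-methylations follow.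
- Merits: the S–S bond is in place from the outset in A1, so no thiol is handled; both halves grow at once; γ-acylation of bis(silyloxy)dienes such as A2 is well established; no transition metal is needed.
- Weak points: every step must succeed twice on one molecule; A3 is a mixture of epimers and enol tautomers that can hardly be purified; the disulfide must survive the base used for lactonisation; the final methylation must choose the 4-hydroxyl over the lactone carbonyl oxygen on both rings.
- Comparison: this road is as short as the chosen one or shorter, and none of its reactions is new. The chosen plan sets against this that both methoxy groups and the lactone carbonyl come from 1, so no O-methylation regiochemistry arises, and that its intermediates are single monomeric compounds.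

Alternative 2: The cut is at C3–C4. The substrate is the Z enol ester methyl (2Z)-3-[(methoxyacetyl)oxy]-2-methyl-13-(tritylsulfanyl)tridec-2-enoate A4. LiN(SiMe3)2 would deprotonate the methoxyacetate CH2 of A4. The enolate carbon attacks the neighbouring methyl ester and closes the ring to 4-hydroxy-3-methoxy-5-methyl-6-[10-(tritylsulfanyl)decyl]-2H-pyran-2-one A5.
- Merits: the ring closure is a known type; the C3 methoxy group arrives with the methoxyacetate; sulfur travels protected as a trityl thioether through metal-free chemistry.
- Weak points: A4 must be made as the pure Z isomer of a tetrasubstituted enol ester by O-acylation of a β-keto ester enolate, where C-acylation and E/Z mixtures compete; the enolate of A4 can fragment to a ketene and a β-keto ester enolate instead of cyclising; A5 still needs a 4-O-methylation that competes with methylation at the carbonyl oxygen, then detritylation and oxidation.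
- Comparison: every reaction type here is precedented, a real advantage over step 3 of the chosen plan. The chosen plan answers with a shorter sequence and with the complete, correctly methylated oxygen pattern taken from 1.

Alternative 3: The cut is at C4–C5 and O1–C6. The two partners are (2E)-3-iodo-2,3-dimethoxyprop-2-enoic acid A6 and the allenylstannane tert-butyl(dimethyl){[12-(tributylstannyl)trideca-10,11-dien-1-yl]oxy}silane A7. Pd(OAc)2 with PPh3 and Bu4NBr would couple A6 with A7. The carboxylate then adds to the central allene carbon and gives 6-[10-(tert-butyldimethylsilyloxy)decyl]-3,4-dimethoxy-5-methyl-2H-pyran-2-one A8.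
- Merits: like the chosen plan it forms the ring at the final oxidation level with both methoxy groups in place, and it is convergent.
- Weak points: A6 is an α,β-dialkoxy-β-iodoacrylic acid of defined geometry whose preparation and stability are open questions; A7 is a trisubstituted stannylallene needing several steps; protodestannylation and 5-exo attack of the carboxylate compete; A8 is still three operations from a sulfur function.
- Comparison: in the key step this road is no weaker than the chosen one and rests on a known tandem process. The chosen plan sets against it that its two building blocks, 4 and 6, are each one step from commercial materials and that the chain already ends in a leaving group.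

Key step: step 4

## Route

Assumption: acylcyclobutenone 8 is taken to survive the coupling at 20 °C and a cold work-up. If its ring opening already sets in there, the crude product of step 3 is heated directly and the same bonds form in the same order.

Remark: compounds 3, 4 and 8 are racemic; one enantiomer is drawn in each SMILES string.

Step 1
Reactants: 1 dimethyl squarate (3,4-dimethoxycyclobut-3-ene-1,2-dione); 2 methyllithium
Product: 4 2,3-dimethoxy-1-methyl-4-oxocyclobut-2-en-1-yl benzoate (racemic), via lithium alkoxide 3 (not isolated)
Conditions: THF, −78 °C; then BzCl, −78 → 0 °C; NaHCO3 work-up
Reagents that add atoms: benzoyl chloride, O=C(Cl)c1ccccc1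
Why: 1,2-Addition of an organolithium to one carbonyl of a squarate ester stops at the mono-adduct at −78 °C because the alkoxide of 3 deactivates the remaining vinylogous ester carbonyl; O-acylation of the lithium alkoxide in the same flask gives the tertiary ester without any acid, under which the free carbinol would lose its C2 O-methyl group. The quaternary centre C4 is formed as a racemate and is erased in step 4.

Step 2
Reactants: 5 1-bromo-10-chlorodecane
Product: 6 (10-chlorodecyl)zinc bromide (THF solution, LiCl complex)
Conditions: Zn dust (activated with BrCH2CH2Br and Me3SiCl), LiCl, THF, 50 °C
Reagents that add atoms: zinc, [Zn]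
Why: Direct insertion of LiCl-activated zinc into a primary C–Br bond is standard; the C–Cl bond does not insert at this temperature, so the chloride remains as the later handle for sulfur.

Step 3
Reactants: 4 2,3-dimethoxy-1-methyl-4-oxocyclobut-2-en-1-yl benzoate; 6 (10-chlorodecyl)zinc bromide; 7 carbon monoxide
Product: 8 4-(11-chloroundecanoyl)-2,3-dimethoxy-4-methylcyclobut-2-en-1-one (racemic)
Conditions: Pd(PPh3)4 (5 mol %), CO (1 atm), THF–NMP, 20 °C, slow addition of 6; cold work-up
Reagents that add atoms: none
Why: Proposed new method: zerovalent palladium should ionise the tertiary allylic benzoate to an η3-oxocyclobutenyl palladium benzoate, zinc-to-palladium transmetalation then gives an allyl(alkyl)palladium whose sp3–sp3 reductive elimination is slow enough for carbon monoxide to insert into the Pd–alkyl bond, and acyl–allyl reductive elimination forms the C4–C(acyl) bond; bond formation is expected at the methyl-bearing terminus C4, which carried the leaving group, because this keeps both methoxy groups on the enone double bond, and an inner-sphere acyl transfer avoids the attack at the oxocarbenium-like C2 that a soft external nucleophile would make. The closest known reaction types are the Pd(PPh3)4-catalysed three-component ketone synthesis from allylic benzoates, carbon monoxide and alkylzinc halides and the carbonylative coupling of 4-chlorocyclobut-2-enones with alkenyl- and aryltin reagents; alkylzinc halides do not add to the ring ketone or the benzoate at 20 °C and the primary chloride is inert to the catalyst.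

Step 4
Reactants: 8 4-(11-chloroundecanoyl)-2,3-dimethoxy-4-methylcyclobut-2-en-1-one
Product: 10 6-(10-chlorodecyl)-3,4-dimethoxy-5-methyl-2H-pyran-2-one, via acylvinylketene 9 (not isolated)
Conditions: PhMe (0.02 M, dry), 90 °C
Reagents that add atoms: none
Why: Heating opens the cyclobutenone by conrotatory 4π electrocyclic cleavage of the C1–C4 bond to the 2-acylvinylketene 9. The ketone oxygen then adds to the ketene carbon in a six-electron oxa-electrocyclisation (6-endo with respect to the new O1–C2 bond, probably pseudopericyclic), which closes the only new ring, the 2-pyranone, directly at the final oxidation level. The closest known reaction type is the thermal rearrangement of 4-acylcyclobut-2-enones to 2-pyranones, the closing event of carbonylative couplings of 4-halocyclobutenones. No stereocentre is created: the quaternary C4 of 8 becomes the sp2 carbon C5, so the racemic nature of 8 is without consequence. The selectivity needed is torquoselectivity, with the acyl group rotating inward so that it lies next to the ketene. The acceptor character of the acyl group favours inward rotation, and the methyl group prefers to turn outward. The opening is also reversible, so a ketene with the acyl group outside returns to 8 while the correct isomer is drained irreversibly by lactone formation. Dilution and dry solvent keep 9 from dimerising or being trapped, and the chain chloride is a spectator.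

Step 5
Reactants: 10 6-(10-chlorodecyl)-3,4-dimethoxy-5-methyl-2H-pyran-2-one
Product: 11 S-[10-(3,4-dimethoxy-5-methyl-2-oxo-2H-pyran-6-yl)decyl] ethanethioate
Conditions: CH3C(O)SK, NaI (cat.), DMF, 50 °C
Reagents that add atoms: potassium thioacetate, CC(=O)[S-].[K+]
Why: SN2 displacement of the primary chloride, accelerated by iodide exchange (Finkelstein catalysis); thioacetate is a soft, weakly basic nucleophile that should leave the pyranone lactone alone.

Step 6
Reactants: 11 S-[10-(3,4-dimethoxy-5-methyl-2-oxo-2H-pyran-6-yl)decyl] ethanethioate (two molecules)
Product: 13 lehualide K, via thiol 12 (not isolated)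
Conditions: K2CO3, MeOH–THF (degassed), 0 °C; then I2, 0 → 20 °C
Reagents that add atoms: none
Why: Methoxide-mediated transesterification of the thioester releases the thiolate of 12, which iodine oxidises at once to the symmetrical disulfide (thiol-to-disulfide oxidation); running both in one flask at 0 °C keeps the contact of thiolate and base with the pyranone short.

## Compound list

1 | dimethyl squarate (3,4-dimethoxycyclobut-3-ene-1,2-dione) | COC1=C(OC)C(=O)C1=O | starting material
2 | methyllithium | [Li]C | starting material
3 | lithium 2,3-dimethoxy-1-methyl-4-oxocyclobut-2-en-1-olate (racemic, one enantiomer drawn) | COC1=C(OC)[C@](C)([O-])C1=O.[Li+] | intermediate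
4 | 2,3-dimethoxy-1-methyl-4-oxocyclobut-2-en-1-yl benzoate (racemic, one enantiomer drawn) | COC1=C(OC)[C@](C)(OC(=O)c2ccccc2)C1=O | intermediate
5 | 1-bromo-10-chlorodecane | ClCCCCCCCCCCBr | starting material
6 | (10-chlorodecyl)zinc bromide | ClCCCCCCCCCC[Zn]Br | intermediate
7 | carbon monoxide | [C-]#[O+] | starting material
8 | 4-(11-chloroundecanoyl)-2,3-dimethoxy-4-methylcyclobut-2-en-1-one (racemic, one enantiomer drawn) | COC1=C(OC)[C@@](C)(C(=O)CCCCCCCCCCCl)C1=O | intermediate
9 | (3E)-15-chloro-2,3-dimethoxy-4-methylpentadeca-1,3-diene-1,5-dione (acylvinylketene) | O=C=C(OC)/C(OC)=C(/C)C(=O)CCCCCCCCCCCl | intermediate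
10 | 6-(10-chlorodecyl)-3,4-dimethoxy-5-methyl-2H-pyran-2-one | COc1c(C)c(CCCCCCCCCCCl)oc(=O)c1OC | intermediate
11 | S-[10-(3,4-dimethoxy-5-methyl-2-oxo-2H-pyran-6-yl)decyl] ethanethioate | COc1c(C)c(CCCCCCCCCCSC(C)=O)oc(=O)c1OC | intermediate
12 | 3,4-dimethoxy-5-methyl-6-(10-sulfanyldecyl)-2H-pyran-2-one | COc1c(C)c(CCCCCCCCCCS)oc(=O)c1OC | intermediate
13 | lehualide K, 6,6'-[disulfanediylbis(decane-10,1-diyl)]bis(3,4-dimethoxy-5-methyl-2H-pyran-2-one) | COc1c(C)c(CCCCCCCCCCSSCCCCCCCCCCc2oc(=O)c(OC)c(OC)c2C)oc(=O)c1OC | target

## Step count and risks

Total: 6 steps. Longest linear sequence: 5 steps (steps 1, 3, 4, 5 and 6 from dimethyl squarate 1); step 2 is a one-step side branch.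

**Step 3 (proposed new method).** The most likely failures are transfer of the alkyl group to the ring without uptake of carbon monoxide, and acyl delivery to the methoxy-bearing terminus C2 of the ambident oxocyclobutenyl ligand. Both allyl termini become quaternary and differ only in carrying methyl or methoxy. Loss of the C2 O-methyl group from the ionised intermediate is a third drain. The fallback uses known reactions, needs no carbon monoxide and moves the chain attachment to the pyranone; it sets out from 4 and comes back at 11. Benzoate 4 is coupled with commercial tributyl(1-ethoxyvinyl)stannane (Stille coupling of an allylic ester; Pd2(dba)3, LiCl, DMF, 20 °C) to 4-(1-ethoxyethenyl)-2,3-dimethoxy-4-methylcyclobut-2-en-1-one F1. Cold dilute HCl hydrolyses the enol ether to 4-acetyl-2,3-dimethoxy-4-methylcyclobut-2-en-1-one F2. Heating in toluene performs the same ring expansion to 3,4-dimethoxy-5,6-dimethyl-2H-pyran-2-one F3. LiN(iPr)2 at −78 °C deprotonates the C6 methyl group (vinylogous to the lactone carbonyl), and alkylation with an excess of 1,9-dibromononane gives 6-(10-bromodecyl)-3,4-dimethoxy-5-methyl-2H-pyran-2-one F4. Treating F4 with CH3C(O)SK under the conditions of step 5 gives 11.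

**Step 4 (key step).** The ring expansion may fail through interception of ketene 9 by a second molecule or by traces of water before it closes, or through decomposition of 8 below the temperature of a clean opening. The fallback is ionic instead of pericyclic and runs from 8 to 10. NaOMe in MeOH at 0 °C adds to the ring carbonyl, and the strained 1,3-diketone opens by retro-Claisen cleavage of C1–C4 to methyl (2Z)-15-chloro-2,3-dimethoxy-4-methyl-5-oxopentadec-2-enoate F5, whose Z geometry is inherited from the ring. TsOH in refluxing toluene then closes the enol lactone with loss of methanol and gives 10.

**Step 1.** The tertiary benzoate may ionise during acylation, work-up or chromatography with loss of the C2 O-methyl group, or acylation of the hindered alkoxide may stay incomplete. The fallback sets out from 1. The methyllithium adduct is quenched with NH4Cl and isolated as 4-hydroxy-2,3-dimethoxy-4-methylcyclobut-2-en-1-one F6. Acetylation (Ac2O, Et3N, DMAP) gives 2,3-dimethoxy-1-methyl-4-oxocyclobut-2-en-1-yl acetate F7, a poorer leaving group that should survive handling. F7 takes the place of 4 in step 3, and the route is rejoined at 8.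

**Step 6.** Methoxide or thiolate may open or add to the pyranone before oxidation is complete, and thiol exchange may leave mixed sulfur species. The fallback avoids free thiolate and base and sets out from 10. Finkelstein exchange (NaI, acetone, reflux) gives 6-(10-iododecyl)-3,4-dimethoxy-5-methyl-2H-pyran-2-one F8. Sulfur transfer with benzyltriethylammonium tetrathiomolybdate, (BnEt3N)2MoS4, in MeCN at 20 °C converts primary halides directly into symmetrical disulfides and rejoins the route at 13.

## Further compounds

F1 | step 3 | 4-(1-ethoxyethenyl)-2,3-dimethoxy-4-methylcyclobut-2-en-1-one (racemic, one enantiomer drawn) | COC1=C(OC)[C@@](C)(C(=C)OCC)C1=O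
F2 | step 3 | 4-acetyl-2,3-dimethoxy-4-methylcyclobut-2-en-1-one (racemic, one enantiomer drawn) | COC1=C(OC)[C@@](C)(C(C)=O)C1=O
F3 | step 3 | 3,4-dimethoxy-5,6-dimethyl-2H-pyran-2-one | COc1c(C)c(C)oc(=O)c1OC
F4 | step 3 | 6-(10-bromodecyl)-3,4-dimethoxy-5-methyl-2H-pyran-2-one | COc1c(C)c(CCCCCCCCCCBr)oc(=O)c1OC
F5 | step 4 | methyl (2Z)-15-chloro-2,3-dimethoxy-4-methyl-5-oxopentadec-2-enoate (racemic at C4, one enantiomer drawn) | COC(=O)/C(OC)=C(OC)\[C@@H](C)C(=O)CCCCCCCCCCCl
F6 | step 1 | 4-hydroxy-2,3-dimethoxy-4-methylcyclobut-2-en-1-one (racemic, one enantiomer drawn) | COC1=C(OC)[C@](C)(O)C1=O
F7 | step 1 | 2,3-dimethoxy-1-methyl-4-oxocyclobut-2-en-1-yl acetate (racemic, one enantiomer drawn) | COC1=C(OC)[C@](C)(OC(C)=O)C1=O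
F8 | step 6 | 6-(10-iododecyl)-3,4-dimethoxy-5-methyl-2H-pyran-2-one | COc1c(C)c(CCCCCCCCCCI)oc(=O)c1OC
A1 | alternative 1 | 11,11'-disulfanediyldi(undecanoyl chloride) | O=C(Cl)CCCCCCCCCCSSCCCCCCCCCCC(=O)Cl
A2 | alternative 1 | 1,2-dimethoxy-1,3-bis(trimethylsilyloxy)penta-1,3-diene (double-bond geometry not specified) | COC(O[Si](C)(C)C)=C(OC)C(O[Si](C)(C)C)=CC
A3 | alternative 1 | bis(3,5-dioxo ester) disulfide, dimethyl 15,15'-disulfanediylbis(2-methoxy-4-methyl-3,5-dioxopentadecanoate) (keto form; labile centres, mixture of epimers and enol tautomers) | COC(=O)C(OC)C(=O)C(C)C(=O)CCCCCCCCCCSSCCCCCCCCCCC(=O)C(C)C(=O)C(OC)C(=O)OC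
A4 | alternative 2 | methyl (2Z)-3-[(methoxyacetyl)oxy]-2-methyl-13-(tritylsulfanyl)tridec-2-enoate | COCC(=O)O/C(CCCCCCCCCCSC(c1ccccc1)(c1ccccc1)c1ccccc1)=C(/C)C(=O)OC
A5 | alternative 2 | 4-hydroxy-3-methoxy-5-methyl-6-[10-(tritylsulfanyl)decyl]-2H-pyran-2-one | COc1c(O)c(C)c(CCCCCCCCCCSC(c2ccccc2)(c2ccccc2)c2ccccc2)oc1=O
A6 | alternative 3 | (2E)-3-iodo-2,3-dimethoxyprop-2-enoic acid | OC(=O)/C(OC)=C(/OC)I
A7 | alternative 3 | tert-butyl(dimethyl){[12-(tributylstannyl)trideca-10,11-dien-1-yl]oxy}silane (racemic allene) | CCCC[Sn](CCCC)(CCCC)C(C)=C=CCCCCCCCCCO[Si](C)(C)C(C)(C)C
A8 | alternative 3 | 6-[10-(tert-butyldimethylsilyloxy)decyl]-3,4-dimethoxy-5-methyl-2H-pyran-2-one | COc1c(C)c(CCCCCCCCCCO[Si](C)(C)C(C)(C)C)oc(=O)c1OC
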